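**Retrosynthetic overview**
1. Feature: ring A of unit 1 (C4a, C5, C6, C7, C8, C8a of the 5-hydroxy-7-methoxychromone) is a phloroglucinol ring methylated on O7 alone. This is the fold of a poly-β-carbonyl chain whose C7-destined carbonyl is kept as a methyl enol ether.
2. Key disconnection: ring A bond C4a–C5 (chain C6 to ester C1). It is a Claisen closure of a methyl (E)-3-methoxy-5,7,9-trioxonon-2-enoate that already carries the linker aryl group at C8 and the 4-benzyloxyphenyl group at C9. The resulting 2,6-dihydroxy-4-methoxyphenyl ketone is symmetric about its acyl carbon, so O5 and O7 never have to be told apart.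
3. The chain is released by methanolysis of a 4-methoxy-2-pyrone, whose ring fixes the (E)-geometry. The pyrone side chain is built by two carbanion acylations: C6–C7 with an arylacetate and C8–C9 with a benzoate.
4. Unit 2 is grown on the unmasked aldehyde of the linker ring by Claisen–Schmidt condensation with dibenzyl phloroacetophenone, oxidative cyclisation and global hydrogenolysis.
5. Ring order: ring A of unit 1, ring C of unit 1, ring C of unit 2. Ring B of unit 1, the linker ring (ring B of unit 2) and ring A of unit 2 are bought.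

Key step: step 7

Remark on the chemistry: the chain is not made by acylating a 1,3-diketone dianion with dimethyl (E)-3-methoxyglutaconate, because the doubly activated CH2 of that diester would protonate the dianion and end as an inert delocalised anion, so the pyrone brings in the same five carbons as the nucleophile; chain numbering C1–C9 is that of compound 10, C8 of 9–12 is a freely enolising centre drawn without configuration, and polycarbonyl compounds are drawn as keto tautomers.

**Step 1**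
Reactants: 1 3-bromo-4-hydroxybenzaldehyde
Product: 2 4-(benzyloxy)-3-bromobenzaldehyde
Conditions: BnBr, K2CO3, DMF, 25 °C
Reagents that add atoms: benzyl bromide, BrCc1ccccc1
Why: Williamson ether synthesis on the only acidic OH; the benzyl ether should withstand the organozinc, amide-base, Mg(OMe)2 and aqueous-acid steps and falls in the last step.

**Step 2**
Reactants: 2 4-(benzyloxy)-3-bromobenzaldehyde
Product: 3 2-[4-(benzyloxy)-3-bromophenyl]-1,3-dioxolane
Conditions: HOCH2CH2OH, p-TsOH·H2O (cat.), toluene, reflux (Dean–Stark)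
Reagents that add atoms: ethylene glycol, OCCO
Why: Acid-catalysed acetalisation driven by azeotropic removal of water; the dioxolane hides the aldehyde from every carbanion and alkoxide used up to step 7.

**Step 3**
Reactants: 3 2-[4-(benzyloxy)-3-bromophenyl]-1,3-dioxolane; 4 bromo(2-ethoxy-2-oxoethyl)zinc
Product: 5 ethyl [2-(benzyloxy)-5-(1,3-dioxolan-2-yl)phenyl]acetate
Conditions: Pd(dba)2 (2 mol %), P(t-Bu)3 (2 mol %), THF, 25 → 50 °C
Reagents that add atoms: none
Why: Negishi-type coupling of a Reformatsky reagent (palladium-catalysed α-arylation of a zinc ester enolate), in which oxidative addition of zerovalent palladium into C–Br, transmetalation and reductive elimination form the aryl–C8 bond under nearly neutral conditions that spare acetal and benzyl ether and stop at monoarylation.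

**Step 4**
Reactants: 6 4-methoxy-6-methyl-2H-pyran-2-one; 5 ethyl [2-(benzyloxy)-5-(1,3-dioxolan-2-yl)phenyl]acetate
Product: 7 6-{3-[2-(benzyloxy)-5-(1,3-dioxolan-2-yl)phenyl]-2-oxopropyl}-4-methoxy-2H-pyran-2-one
Conditions: LiN(i-Pr)2 (2.2 equiv), 6 (2.2 equiv), THF, −78 °C; then 5 (1 equiv), −78 → −10 °C; AcOH quench
Reagents that add atoms: none
Why: Crossed Claisen acylation of the laterally lithiated pyrone, in which LiN(i-Pr)2 removes a proton of the 6-methyl group (vinylogous to the lactone carbonyl), the carbanion delocalised over the whole pyrone should be no stronger a base than the enolate of 5 and so acylates the ester, and the second equivalent takes the acidic C6–H of 7 and pulls the equilibrium over (chain bond C6–C7).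

**Step 5**
Reactants: 7 6-{3-[2-(benzyloxy)-5-(1,3-dioxolan-2-yl)phenyl]-2-oxopropyl}-4-methoxy-2H-pyran-2-one; 8 methyl 4-(benzyloxy)benzoate
Product: 9 2-[2-(benzyloxy)-5-(1,3-dioxolan-2-yl)phenyl]-1-[4-(benzyloxy)phenyl]-4-(4-methoxy-2-oxo-2H-pyran-6-yl)butane-1,3-dione
Conditions: LiN(i-Pr)2 (3.2 equiv), THF, −78 → −20 °C; then 8, −78 → 0 °C; AcOH quench
Reagents that add atoms: none
Why: γ-Acylation of a 1,3-dicarbonyl-type dianion, in which the first equivalent of base ionises C6 (between ketone and pyrone), the second the benzylic C8, the later-formed and more basic C8 carbanion attacks the non-enolisable ester, and the third equivalent stores 9 as its stable enolate (chain bond C8–C9).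

**Step 6**
Reactants: 9 2-[2-(benzyloxy)-5-(1,3-dioxolan-2-yl)phenyl]-1-[4-(benzyloxy)phenyl]-4-(4-methoxy-2-oxo-2H-pyran-6-yl)butane-1,3-dione
Product: 10 methyl (2E)-8-[2-(benzyloxy)-5-(1,3-dioxolan-2-yl)phenyl]-9-[4-(benzyloxy)phenyl]-3-methoxy-5,7,9-trioxonon-2-enoate
Conditions: Mg(OMe)2 (3 equiv), MeOH–THF, 0 → 20 °C; cold dilute AcOH quench; used crude
Reagents that add atoms: methanol (delivered as the methoxide of Mg(OMe)2), CO
Why: Alkoxide methanolysis (transesterification) of the enol lactone, in which methoxide adds to the lactone carbonyl, the C5 enolate leaves and is held as the magnesium chelate of the new 1,3,5-triketone, only the (E)-enol ether can result because C1 and C4 were cis in the ring, and C–C bond formation should not yet set in at or below room temperature.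

**Step 7**
Reactants: 10 methyl (2E)-8-[2-(benzyloxy)-5-(1,3-dioxolan-2-yl)phenyl]-9-[4-(benzyloxy)phenyl]-3-methoxy-5,7,9-trioxonon-2-enoate
Product: 11 2-[2-(benzyloxy)-5-(1,3-dioxolan-2-yl)phenyl]-1-[4-(benzyloxy)phenyl]-3-(2,6-dihydroxy-4-methoxyphenyl)propane-1,3-dione
Conditions: Mg(OMe)2 (6 equiv), MeOH, reflux; cold dilute AcOH quench
Reagents that add atoms: none
Why: Proposed new method: Mg(OMe)2 turns 10 into the magnesium chelate of its C5/C7/C9 triketone; chain carbon C6 of this chelate adds to the ester carbonyl C1, methoxide is expelled, and the first-formed keto tautomer enolises at once to the benzene ring, so that bond C4a–C5 and ring A are made while the enol-ether methyl ends up as the O7 methyl group. The closest known reaction type is the biomimetic Claisen cyclisation of 7-aryl-3,5,7-trioxoheptanoate esters to 2,4,6-trihydroxyphenyl ketones, which has not been shown for a chain that carries a methyl enol ether at C3 and an aryl-substituted 1,3-diketone at its far end. Ring A closes 6-exo-trig at the ester carbonyl, a mode open to the enolate in both its enolendo (C5=C6) and enolexo (C6=C7) form, and it is geometrically possible only because the (E)-double bond keeps C1 and C4 on the same side. No stereocentre is created, and C8 remains a freely enolising position. The selectivity needed is C6-to-C1 acylation over the aldol closures C4-to-C9 and C2-to-C7: C7 and C9 belong to the most acidic site of the molecule (C8–H) and sit as a chelated, sterically screened enolate that is a poor acceptor and also resists retro-Claisen cleavage, whereas C2 is vinylic. Lactonisation back to 9 is reversible in methanol, but aromatisation to the chelated magnesium phenoxide is not, so the equilibria should drain towards 11.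

**Step 8**
Reactants: 11 2-[2-(benzyloxy)-5-(1,3-dioxolan-2-yl)phenyl]-1-[4-(benzyloxy)phenyl]-3-(2,6-dihydroxy-4-methoxyphenyl)propane-1,3-dione
Product: 13 4-(benzyloxy)-3-{2-[4-(benzyloxy)phenyl]-5-hydroxy-7-methoxy-4-oxo-4H-chromen-3-yl}benzaldehyde, via formyl diketone 12 (not isolated)
Conditions: 2 M aq HCl, THF, 50 °C
Reagents that add atoms: water, O
Why: The aqueous acid first hydrolyses the dioxolane and then effects the cyclodehydration known from the last stage of the Baker–Venkataraman flavone synthesis, in which either of the two equivalent ortho hydroxyls adds to the C9 ketone (6-exo-trig) and loss of water closes ring C to one chromone only, benzyl and methyl ethers being inert.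

**Step 9**
Reactants: 14 1-(2,4,6-trihydroxyphenyl)ethanone
Product: 15 1-[2,4-bis(benzyloxy)-6-hydroxyphenyl]ethanone
Conditions: BnBr (2.1 equiv), K2CO3, DMF, 60 °C
Reagents that add atoms: benzyl bromide, BrCc1ccccc1
Why: Williamson ether synthesis with two equivalents of halide; once one ortho hydroxyl has reacted, the other is locked in a hydrogen bond to the acetyl carbonyl and stays free, as step 11 requires.

**Step 10**
Reactants: 13 4-(benzyloxy)-3-{2-[4-(benzyloxy)phenyl]-5-hydroxy-7-methoxy-4-oxo-4H-chromen-3-yl}benzaldehyde; 15 1-[2,4-bis(benzyloxy)-6-hydroxyphenyl]ethanone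
Product: 16 (2E)-3-(4-(benzyloxy)-3-{2-[4-(benzyloxy)phenyl]-5-hydroxy-7-methoxy-4-oxo-4H-chromen-3-yl}phenyl)-1-[2,4-bis(benzyloxy)-6-hydroxyphenyl]prop-2-en-1-one
Conditions: KOH (50 % aq), EtOH–THF, 25 °C; then 1 M HCl to pH 5
Reagents that add atoms: none
Why: Claisen–Schmidt condensation, in which the acetophenone enolate adds to the non-enolisable aldehyde and E1cB loss of water gives the conjugated (E)-enone as the thermodynamic product, the chromone of unit 1 being shielded from hydroxide by its 5-phenoxide and its two aryl groups.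

**Step 11**
Reactants: 16 (2E)-3-(4-(benzyloxy)-3-{2-[4-(benzyloxy)phenyl]-5-hydroxy-7-methoxy-4-oxo-4H-chromen-3-yl}phenyl)-1-[2,4-bis(benzyloxy)-6-hydroxyphenyl]prop-2-en-1-one
Product: 18 5,7-bis(benzyloxy)-2-(4-(benzyloxy)-3-{2-[4-(benzyloxy)phenyl]-5-hydroxy-7-methoxy-4-oxo-4H-chromen-3-yl}phenyl)-4H-chromen-4-one, via flavanone 17 (not isolated)
Conditions: I2 (10 mol %), DMSO, 125 °C
Reagents that add atoms: none
Why: Iodine/DMSO oxidative cyclisation of a 2'-hydroxychalcone, in which oxa-Michael closure (6-endo-trig) gives the racemic flavanone, α-iodination and loss of HI give the flavone, DMSO reoxidises HI so that iodine stays catalytic, and any stray ring iodination or loss of the peri benzyl group would be undone or harmless in step 12.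

**Step 12**
Reactants: 18 5,7-bis(benzyloxy)-2-(4-(benzyloxy)-3-{2-[4-(benzyloxy)phenyl]-5-hydroxy-7-methoxy-4-oxo-4H-chromen-3-yl}phenyl)-4H-chromen-4-one
Product: 19 5,7-dihydroxy-2-{4-hydroxy-3-[5-hydroxy-2-(4-hydroxyphenyl)-7-methoxy-4-oxo-4H-chromen-3-yl]phenyl}-4H-chromen-4-one (CNP0284832.0)
Conditions: H2 (1 atm), Pd/C, THF–MeOH, 25 °C
Reagents that add atoms: none
Why: Catalytic hydrogenolysis of the four benzyl aryl ethers; the methyl ether, the two chromone C2=C3 bonds (vinylogous esters) and the carbonyl groups should not be touched under one atmosphere of hydrogen at room temperature.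

**Compound list**
1 | 3-bromo-4-hydroxybenzaldehyde | O=Cc1ccc(O)c(Br)c1 | starting material
2 | 4-(benzyloxy)-3-bromobenzaldehyde | O=Cc1ccc(OCc2ccccc2)c(Br)c1 | intermediate
3 | 2-[4-(benzyloxy)-3-bromophenyl]-1,3-dioxolane | Brc1cc(C2OCCO2)ccc1OCc1ccccc1 | intermediate
4 | bromo(2-ethoxy-2-oxoethyl)zinc (commercial Reformatsky reagent solution) | CCOC(=O)C[Zn]Br | starting material
5 | ethyl [2-(benzyloxy)-5-(1,3-dioxolan-2-yl)phenyl]acetate | CCOC(=O)Cc1cc(C2OCCO2)ccc1OCc1ccccc1 | intermediate
6 | 4-methoxy-6-methyl-2H-pyran-2-one | COC1=CC(=O)OC(C)=C1 | starting material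
7 | 6-{3-[2-(benzyloxy)-5-(1,3-dioxolan-2-yl)phenyl]-2-oxopropyl}-4-methoxy-2H-pyran-2-one | COC1=CC(=O)OC(CC(=O)Cc2cc(C3OCCO3)ccc2OCc2ccccc2)=C1 | intermediate
8 | methyl 4-(benzyloxy)benzoate | COC(=O)c1ccc(OCc2ccccc2)cc1 | starting material
9 | 2-[2-(benzyloxy)-5-(1,3-dioxolan-2-yl)phenyl]-1-[4-(benzyloxy)phenyl]-4-(4-methoxy-2-oxo-2H-pyran-6-yl)butane-1,3-dione | COC1=CC(=O)OC(CC(=O)C(c2cc(C3OCCO3)ccc2OCc2ccccc2)C(=O)c2ccc(OCc3ccccc3)cc2)=C1 | intermediate
10 | methyl (2E)-8-[2-(benzyloxy)-5-(1,3-dioxolan-2-yl)phenyl]-9-[4-(benzyloxy)phenyl]-3-methoxy-5,7,9-trioxonon-2-enoate | COC(=O)/C=C(/OC)CC(=O)CC(=O)C(c1cc(C2OCCO2)ccc1OCc1ccccc1)C(=O)c1ccc(OCc2ccccc2)cc1 | intermediate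
11 | 2-[2-(benzyloxy)-5-(1,3-dioxolan-2-yl)phenyl]-1-[4-(benzyloxy)phenyl]-3-(2,6-dihydroxy-4-methoxyphenyl)propane-1,3-dione | COc1cc(O)c(C(=O)C(c2cc(C3OCCO3)ccc2OCc2ccccc2)C(=O)c2ccc(OCc3ccccc3)cc2)c(O)c1 | intermediate
12 | 4-(benzyloxy)-3-{1-[4-(benzyloxy)phenyl]-3-(2,6-dihydroxy-4-methoxyphenyl)-1,3-dioxopropan-2-yl}benzaldehyde (formyl diketone, not isolated) | COc1cc(O)c(C(=O)C(c2cc(C=O)ccc2OCc2ccccc2)C(=O)c2ccc(OCc3ccccc3)cc2)c(O)c1 | intermediate
13 | 4-(benzyloxy)-3-{2-[4-(benzyloxy)phenyl]-5-hydroxy-7-methoxy-4-oxo-4H-chromen-3-yl}benzaldehyde | COc1cc(O)c2c(=O)c(-c3cc(C=O)ccc3OCc3ccccc3)c(-c3ccc(OCc4ccccc4)cc3)oc2c1 | intermediate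
14 | 1-(2,4,6-trihydroxyphenyl)ethanone | CC(=O)c1c(O)cc(O)cc1O | starting material
15 | 1-[2,4-bis(benzyloxy)-6-hydroxyphenyl]ethanone | CC(=O)c1c(O)cc(OCc2ccccc2)cc1OCc1ccccc1 | intermediate
16 | (2E)-3-(4-(benzyloxy)-3-{2-[4-(benzyloxy)phenyl]-5-hydroxy-7-methoxy-4-oxo-4H-chromen-3-yl}phenyl)-1-[2,4-bis(benzyloxy)-6-hydroxyphenyl]prop-2-en-1-one | COc1cc(O)c2c(=O)c(-c3cc(/C=C/C(=O)c4c(O)cc(OCc5ccccc5)cc4OCc4ccccc4)ccc3OCc3ccccc3)c(-c3ccc(OCc4ccccc4)cc3)oc2c1 | intermediate
17 | 5,7-bis(benzyloxy)-2-(4-(benzyloxy)-3-{2-[4-(benzyloxy)phenyl]-5-hydroxy-7-methoxy-4-oxo-4H-chromen-3-yl}phenyl)-2,3-dihydro-4H-chromen-4-one (flavanone, racemic, not isolated) | COc1cc(O)c2c(=O)c(-c3cc(C4CC(=O)c5c(OCc6ccccc6)cc(OCc6ccccc6)cc5O4)ccc3OCc3ccccc3)c(-c3ccc(OCc4ccccc4)cc3)oc2c1 | intermediate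
18 | 5,7-bis(benzyloxy)-2-(4-(benzyloxy)-3-{2-[4-(benzyloxy)phenyl]-5-hydroxy-7-methoxy-4-oxo-4H-chromen-3-yl}phenyl)-4H-chromen-4-one | COc1cc(O)c2c(=O)c(-c3cc(-c4cc(=O)c5c(OCc6ccccc6)cc(OCc6ccccc6)cc5o4)ccc3OCc3ccccc3)c(-c3ccc(OCc4ccccc4)cc3)oc2c1 | intermediate
19 | 5,7-dihydroxy-2-{4-hydroxy-3-[5-hydroxy-2-(4-hydroxyphenyl)-7-methoxy-4-oxo-4H-chromen-3-yl]phenyl}-4H-chromen-4-one (CNP0284832.0) | COc1cc(O)c2c(=O)c(-c3cc(-c4cc(=O)c5c(O)cc(O)cc5o4)ccc3O)c(-c3ccc(O)cc3)oc2c1 | target

**Total step count:** 12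
**Longest linear sequence:** 11 steps (steps 1–8 and 10–12)

**Steps most likely to fail**

1. Step 7 (proposed new method).
   - What may go wrong: the chain may fold through an aldol pathway. It may return to the lactone without forming the C–C bond. Methoxide may cut the C7–C8 or C8–C9 bond by retro-Claisen attack.
   - The fallback uses known chemistry with ring A bought instead of folded. It sets out from 3 and comes back at 13.
   - Miyaura borylation of 3 (B2pin2, PdCl2(dppf), KOAc, dioxane, 90 °C) should give 2-[2-(benzyloxy)-5-(1,3-dioxolan-2-yl)phenyl]-4,4,5,5-tetramethyl-1,3,2-dioxaborolane F1.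
   - Separately, commercial 1-(2,6-dihydroxy-4-methoxyphenyl)ethanone is C-aroylated as its polylithium salt (LiN(SiMe3)2, THF, −78 °C; 4-(benzyloxy)benzoyl chloride). This should give 1-[4-(benzyloxy)phenyl]-3-(2,6-dihydroxy-4-methoxyphenyl)propane-1,3-dione F2.
   - Cyclodehydration (p-TsOH, toluene, reflux) should give 2-[4-(benzyloxy)phenyl]-5-hydroxy-7-methoxy-4H-chromen-4-one F3.
   - Protection (MOMCl, NaH, DMF) should give 2-[4-(benzyloxy)phenyl]-7-methoxy-5-(methoxymethoxy)-4H-chromen-4-one F4.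
   - Lithiation at C3 and iodination (LiN(i-Pr)2, THF, −78 °C; I2) should give 2-[4-(benzyloxy)phenyl]-3-iodo-7-methoxy-5-(methoxymethoxy)-4H-chromen-4-one F5.
   - Suzuki coupling of the boronate with the iodide (Pd(OAc)2, SPhos, K3PO4, toluene–water, 90 °C) should give 3-[2-(benzyloxy)-5-(1,3-dioxolan-2-yl)phenyl]-2-[4-(benzyloxy)phenyl]-7-methoxy-5-(methoxymethoxy)-4H-chromen-4-one F6.
   - 2 M aq HCl in THF at 50 °C then removes the methoxymethyl group and the dioxolane to give 13.

2. Step 5.
   - What may go wrong: the hindered benzylic carbanion may attack the electron-rich ester too slowly. Proton exchange between dianion and product may stall the conversion. Acylation may occur on oxygen.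
   - The fallback replaces acylation by addition and oxidation. It sets out from 7 and comes back at 9.
   - The same dianion of 7 (LiN(i-Pr)2, 2.2 equiv, THF, −78 °C) is added to 4-(benzyloxy)benzaldehyde. This should give 6-{3-[2-(benzyloxy)-5-(1,3-dioxolan-2-yl)phenyl]-4-[4-(benzyloxy)phenyl]-4-hydroxy-2-oxobutyl}-4-methoxy-2H-pyran-2-one F7 as a mixture of diastereomers.
   - Oxidation with Dess–Martin periodinane (NaHCO3, CH2Cl2, 0 °C) then gives 9.

3. Step 4.
   - What may go wrong: proton transfer from the arylacetate to the pyrone carbanion may compete with acylation. The carbanion may also condense with un-ionised pyrone.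
   - The fallback again replaces acylation by addition and oxidation. It sets out from 5 and comes back at 7.
   - Reduction of 5 (i-Bu2AlH, toluene, −78 °C) should give [2-(benzyloxy)-5-(1,3-dioxolan-2-yl)phenyl]acetaldehyde F8.
   - Addition of lithiated 6 (LiN(i-Pr)2, THF, −78 °C) should give racemic 6-{3-[2-(benzyloxy)-5-(1,3-dioxolan-2-yl)phenyl]-2-hydroxypropyl}-4-methoxy-2H-pyran-2-one F9.
   - Dess–Martin periodinane (NaHCO3, CH2Cl2) oxidises this carbinol to 7.

**Further compounds**
F1 | step 7 | 2-[2-(benzyloxy)-5-(1,3-dioxolan-2-yl)phenyl]-4,4,5,5-tetramethyl-1,3,2-dioxaborolane | CC1(C)OB(OC1(C)C)c1cc(C2OCCO2)ccc1OCc1ccccc1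
F2 | step 7 | 1-[4-(benzyloxy)phenyl]-3-(2,6-dihydroxy-4-methoxyphenyl)propane-1,3-dione | COc1cc(O)c(C(=O)CC(=O)c2ccc(OCc3ccccc3)cc2)c(O)c1
F3 | step 7 | 2-[4-(benzyloxy)phenyl]-5-hydroxy-7-methoxy-4H-chromen-4-one | COc1cc(O)c2c(=O)cc(-c3ccc(OCc4ccccc4)cc3)oc2c1
F4 | step 7 | 2-[4-(benzyloxy)phenyl]-7-methoxy-5-(methoxymethoxy)-4H-chromen-4-one | COCOc1cc(OC)cc2oc(-c3ccc(OCc4ccccc4)cc3)cc(=O)c12
F5 | step 7 | 2-[4-(benzyloxy)phenyl]-3-iodo-7-methoxy-5-(methoxymethoxy)-4H-chromen-4-one | COCOc1cc(OC)cc2oc(-c3ccc(OCc4ccccc4)cc3)c(I)c(=O)c12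
F6 | step 7 | 3-[2-(benzyloxy)-5-(1,3-dioxolan-2-yl)phenyl]-2-[4-(benzyloxy)phenyl]-7-methoxy-5-(methoxymethoxy)-4H-chromen-4-one | COCOc1cc(OC)cc2oc(-c3ccc(OCc4ccccc4)cc3)c(-c3cc(C4OCCO4)ccc3OCc3ccccc3)c(=O)c12
F7 | step 5 | 6-{3-[2-(benzyloxy)-5-(1,3-dioxolan-2-yl)phenyl]-4-[4-(benzyloxy)phenyl]-4-hydroxy-2-oxobutyl}-4-methoxy-2H-pyran-2-one (mixture of diastereomers) | COC1=CC(=O)OC(CC(=O)C(c2cc(C3OCCO3)ccc2OCc2ccccc2)C(O)c2ccc(OCc3ccccc3)cc2)=C1
F8 | step 4 | [2-(benzyloxy)-5-(1,3-dioxolan-2-yl)phenyl]acetaldehyde | O=CCc1cc(C2OCCO2)ccc1OCc1ccccc1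
F9 | step 4 | 6-{3-[2-(benzyloxy)-5-(1,3-dioxolan-2-yl)phenyl]-2-hydroxypropyl}-4-methoxy-2H-pyran-2-one (racemic) | COC1=CC(=O)OC(CC(O)Cc2cc(C3OCCO3)ccc2OCc2ccccc2)=C1
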